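**Plan**

1. Numbering used: ring carbons C1–C14; C1 bears the lactone carbon C15 (C16 = lactone C=O, C17 = exocyclic CH2), C2 bears the lactone oxygen, CH3 groups sit on C4, C8 and C12, OAc on C9.
2. Retrosynthesis: acetate and the C15=C17 methylene are removed and C9 is passed through the enone; the 14-membered ring is then cut at C8–C9 to an ynal. The in-ring unit C7=C8(CH3)–C9(O), an E-2-methylallylic alcohol, is what a syn reductive coupling of a methyl-capped alkyne (C7≡C8–CH3) with an aldehyde (C9) delivers, so one nickel-catalysed event gives the ring, the alkene geometry and the C9–O bond.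
3. The γ-lactone is cut at O–C16 (C16 comes from a terminal vinyl group) and the chain at C1–C2: anti-allylboration of an enal (C2–C8) with an (E)-allylboronate (C9–C14, C1, C15, C16).
4. Forward order: two four-step fragments, C1–C2 bond, γ-lactone ring, 14-membered ring, C17 methylene, C9 oxidation and reduction, acetate.
5. Stereochemistry: C1 and C2 come from the chiral phosphoric acid-catalysed allylboration (E-boronate gives anti, hence the trans lactone); C9 comes from CBS reduction of the ring enone; the three E-alkenes come from syn-carbocupration, syn-carboalumination and the syn nickel coupling.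

Key step: step 13

Remark: the known sense of induction of (R)-TRIP (Re-face attack on aryl and α,β-unsaturated aldehydes) is assumed to hold for enal 7; the C9 configuration formed in step 13 is not relied on, since both epimers converge at enone 29. Compounds 1, 3, 8 and 13 are taken as commercial.

**Route**

Step 1
Reactants: 1 pent-3-yn-1-ol
Product: 2 5-bromopent-2-yne
Conditions: CBr4, PPh3, CH2Cl2, 0 °C to rt
Reagents that add atoms: carbon tetrabromide BrC(Br)(Br)Br
Why: Appel reaction of a primary alcohol under neutral conditions, which should leave the internal alkyne untouched.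

Step 2
Reactants: 2 5-bromopent-2-yne; 3 ethyl but-2-ynoate
Product: 5 ethyl (2E)-3-methyloct-2-en-6-ynoate, via pent-3-yn-1-ylmagnesium bromide 4 (not isolated)
Conditions: Mg, THF, 40 °C; CuBr·SMe2 (1 equiv), THF, −45 °C; 3, −78 °C; MeOH then aq. NH4Cl at −78 °C
Reagents that add atoms: none
Why: syn-carbocupration of a 2-ynoate by an alkylcopper reagent, in which alkyl and copper add to the same face and cold protonation with retention places the ester cis to the methyl group, giving the E olefin that becomes C3=C4.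

Step 3
Reactants: 5 ethyl (2E)-3-methyloct-2-en-6-ynoate
Product: 6 (2E)-3-methyloct-2-en-6-yn-1-ol
Conditions: iBu2AlH (2.5 equiv), CH2Cl2, −78 to 0 °C; aq. potassium sodium tartrate (KNaC4H4O6)
Reagents that add atoms: none
Why: 1,2-reduction of an enoate to the allylic alcohol with diisobutylaluminium hydride, which should not touch the alkyne or the olefin geometry.

Step 4
Reactants: 6 (2E)-3-methyloct-2-en-6-yn-1-ol
Product: 7 (2E)-3-methyloct-2-en-6-ynal
Conditions: MnO2, CH2Cl2, rt
Reagents that add atoms: none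
Why: allylic oxidation with MnO2, which is selective for the allylic alcohol and should preserve the E geometry.

Step 5
Reactants: 8 hex-1-en-5-yne
Product: 11 (3E)-4-methylocta-3,7-dien-1-ol, via alkenyldimethylalane 9 (not isolated), via lithium alkenylalanate 10 (not isolated)
Conditions: Me3Al (2 equiv), Cp2ZrCl2 (0.25 equiv), ClCH2CH2Cl, 0 °C to rt; evaporation; n-BuLi, hexane–THF, −30 °C; ethylene oxide, −30 °C to rt; cold dilute HCl
Reagents that add atoms: trimethylaluminium C[Al](C)C; ethylene oxide C1CO1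
Why: Negishi zirconium-catalysed syn-methylalumination of the terminal alkyne (the terminal alkene should be inert), then alkenyl transfer from the alanate to the epoxide with retention, which sets the E C11=C12 olefin.

Step 6
Reactants: 11 (3E)-4-methylocta-3,7-dien-1-ol
Product: 12 tert-butyl{[(3E)-4-methylocta-3,7-dien-1-yl]oxy}diphenylsilane
Conditions: TBDPSCl, imidazole, CH2Cl2, rt
Reagents that add atoms: tert-butyl(chloro)diphenylsilane CC(C)(C)[Si](Cl)(c1ccccc1)c1ccccc1
Why: silylation of the primary alcohol; the TBDPS ether should survive the organolithium, acid-catalyst and borane steps that follow.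

Step 7
Reactants: 12 tert-butyl{[(3E)-4-methylocta-3,7-dien-1-yl]oxy}diphenylsilane; 13 2-ethenyl-4,4,5,5-tetramethyl-1,3,2-dioxaborolane
Product: 14 tert-butyl{[(3E,7E)-4-methyl-8-(4,4,5,5-tetramethyl-1,3,2-dioxaborolan-2-yl)octa-3,7-dien-1-yl]oxy}diphenylsilane
Conditions: second-generation Grubbs catalyst RuCl2(=CHPh)(PCy3)(H2IMes) (5 mol %), CH2Cl2, 40 °C
Reagents that add atoms: none
Why: olefin cross-metathesis of a terminal alkene with a vinylboronate, expected to be E-selective and to leave the trisubstituted alkene alone.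

Step 8
Reactants: 14 tert-butyl{[(3E,7E)-4-methyl-8-(4,4,5,5-tetramethyl-1,3,2-dioxaborolan-2-yl)octa-3,7-dien-1-yl]oxy}diphenylsilane
Product: 16 tert-butyl{[(3E,7E)-4-methyl-9-(4,4,5,5-tetramethyl-1,3,2-dioxaborolan-2-yl)nona-3,7-dien-1-yl]oxy}diphenylsilane, via chloromethyl boronate complex 15 (not isolated)
Conditions: BrCH2Cl, n-BuLi, THF, −78 °C to rt
Reagents that add atoms: bromochloromethane ClCBr
Why: Matteson homologation, in which chloromethyllithium made in situ adds to boron and 1,2-migration of the alkenyl group with loss of chloride gives the (E)-allylboronate with retention of olefin geometry.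

Step 9
Reactants: 7 (2E)-3-methyloct-2-en-6-ynal; 16 tert-butyl{[(3E,7E)-4-methyl-9-(4,4,5,5-tetramethyl-1,3,2-dioxaborolan-2-yl)nona-3,7-dien-1-yl]oxy}diphenylsilane
Product: 17 (6E,8R,9R,12E)-15-[(tert-butyldiphenylsilyl)oxy]-9-ethenyl-6,12-dimethylpentadeca-6,12-dien-2-yn-8-ol
Conditions: (R)-TRIP [(R)-3,3′-bis(2,4,6-triisopropylphenyl)-1,1′-binaphthyl-2,2′-diyl hydrogen phosphate] (5 mol %), 4 Å molecular sieves, toluene, −30 to 0 °C; aqueous work-up
Reagents that add atoms: none
Why: chiral phosphoric acid-catalysed allylboration through a closed chair transition state, in which the E-boronate gives the anti relationship (the later trans lactone) and the catalyst directs attack to the Re face of the enal, setting C2 and C1 of the target as 8R and 9R here.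

Step 10
Reactants: 17 (6E,8R,9R,12E)-15-[(tert-butyldiphenylsilyl)oxy]-9-ethenyl-6,12-dimethylpentadeca-6,12-dien-2-yn-8-ol
Product: 19 (3R,4R,5E)-3-{(3E)-6-[(tert-butyldiphenylsilyl)oxy]-3-methylhex-3-en-1-yl}-6-methylundec-5-en-9-yne-1,4-diol, via bis(9-BBN) adduct 18 (not isolated)
Conditions: 9-BBN (2.5 equiv), THF, 0 °C to rt; then aq. NaOH, H2O2, 0 °C
Reagents that add atoms: hydrogen peroxide OO
Why: anti-Markovnikov hydroboration–oxidation with 9-BBN, which reacts far faster with a monosubstituted alkene than with trisubstituted alkenes or an internal alkyne, so no stereocentre is touched.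

Step 11
Reactants: 19 (3R,4R,5E)-3-{(3E)-6-[(tert-butyldiphenylsilyl)oxy]-3-methylhex-3-en-1-yl}-6-methylundec-5-en-9-yne-1,4-diol
Product: 20 (3R,4R,5E)-3-[(3E)-6-hydroxy-3-methylhex-3-en-1-yl]-6-methylundec-5-en-9-yne-1,4-diol
Conditions: TBAF, THF, rt
Reagents that add atoms: none
Why: fluoride cleavage of the silyl ether, under which nothing else in the molecule is labile.

Step 12
Reactants: 20 (3R,4R,5E)-3-[(3E)-6-hydroxy-3-methylhex-3-en-1-yl]-6-methylundec-5-en-9-yne-1,4-diol
Product: 22 (4R,5R)-5-[(1E)-2-methylhept-1-en-5-yn-1-yl]-4-[(3E)-3-methyl-6-oxohex-3-en-1-yl]oxolan-2-one, via γ-lactol aldehyde 21 (not isolated)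
Conditions: TEMPO (0.3 equiv), PhI(OAc)2 (3.5 equiv), CH2Cl2, rt; rapid filtration, used at once
Reagents that add atoms: none
Why: oxoammonium (TEMPO) oxidation selective for primary alcohols, in which the C16 aldehyde is trapped by the C2 hydroxyl as a γ-lactol and oxidised on to the lactone while the C9 alcohol stops at the aldehyde in the anhydrous medium.

Step 13
Reactants: 22 (4R,5R)-5-[(1E)-2-methylhept-1-en-5-yn-1-yl]-4-[(3E)-3-methyl-6-oxohex-3-en-1-yl]oxolan-2-one
Product: 23 (1R,2R,3E,7E,11E)-9-[(triethylsilyl)oxy]cembra-3,7,11-trien-16,2-olide (C9 epimers)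
Conditions: Ni(COD)2 (0.3 equiv), IMes·HCl [1,3-bis(2,4,6-trimethylphenyl)imidazolium chloride] (0.3 equiv), KOtBu (0.3 equiv), Et3SiH (5 equiv), THF, rt; 22 added by syringe pump over 6 h to 0.005 M
Reagents that add atoms: triethylsilane CC[SiH](CC)CC
Why: Zerovalent nickel carrying the small carbene IMes binds the C7≡C8 alkyne and the C9 aldehyde and couples them oxidatively to an oxanickelacyclopentene containing the new C8–C9 bond; σ-bond metathesis of the Ni–O bond with Et3SiH and C7–H reductive elimination then release the silyl ether and the catalyst. The closest known reaction type is the nickel–carbene-catalysed reductive macrocyclization of ynals with silanes, which with methyl-capped alkynes and a small carbene closes in the endocyclic mode. The ring closes as a 14-membered carbocycle, endo with respect to the alkyne (both C7 and C8 end up in the ring), the tether being long enough to span the metallacycle. The only new stereocentre, C9, arises under weak macrocyclic substrate control and is deliberately not relied on: both epimers are carried forward, converge at enone 29 and C9 is reset by reagent control in step 17. The step needs regioselectivity for C–C bond formation at C8 and not C7, secured by the small methyl cap on C8 together with the small ligand, which place the bulkier tethered substituent next to nickel; it needs E geometry, which follows from syn addition of C9 and H across the alkyne; and it needs ring closure over oligomerization, secured by slow addition at high dilution. The γ-lactone (still without the enoate that would bind nickel) and the trisubstituted alkenes should be spectators, and limiting KOtBu to the amount of imidazolium salt should keep the β,γ-unsaturated aldehyde from enolizing.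

Step 14
Reactants: 23 (1R,2R,3E,7E,11E)-9-[(triethylsilyl)oxy]cembra-3,7,11-trien-16,2-olide (C9 epimers)
Product: 27 (1R,2S,3E,7E,11E)-9-[(triethylsilyl)oxy]cembra-3,7,11,15(17)-tetraen-16,2-olide (C9 epimers), via lithium enolate 24 (not isolated), via Mannich base 25 (not isolated), via trimethylammonium iodide 26 (not isolated)
Conditions: LDA, THF, −78 °C; CH2=NMe2+ I− (Eschenmoser's salt), −78 °C to rt; then MeI, MeOH, rt; then aq. NaHCO3, EtOAc, rt
Reagents that add atoms: N,N-dimethylmethyleneiminium iodide C=[N+](C)C.[I-]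
Why: Mannich aminomethylation of the lactone enolate followed by quaternization and base-induced elimination, the standard α-methylenation of γ-lactones; the temporary α-stereocentre of 25 disappears on elimination and the silyl ether shields C9–O from the base.

Step 15
Reactants: 27 (1R,2S,3E,7E,11E)-9-[(triethylsilyl)oxy]cembra-3,7,11,15(17)-tetraen-16,2-olide (C9 epimers)
Product: 28 (1R,2S,3E,7E,11E)-9-hydroxycembra-3,7,11,15(17)-tetraen-16,2-olide (C9 epimers)
Conditions: HF·pyridine, pyridine, THF, 0 °C
Reagents that add atoms: none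
Why: buffered fluoride cleavage of the triethylsilyl ether, chosen over basic fluoride so that the α-methylene lactone is not exposed to a nucleophilic base.

Step 16
Reactants: 28 (1R,2S,3E,7E,11E)-9-hydroxycembra-3,7,11,15(17)-tetraen-16,2-olide (C9 epimers)
Product: 29 (1R,2S,3E,7E,11E)-9-oxocembra-3,7,11,15(17)-tetraen-16,2-olide
Conditions: Dess–Martin periodinane, CH2Cl2, 0 °C to rt; used at once
Reagents that add atoms: none
Why: Dess–Martin oxidation of the allylic alcohol under near-neutral conditions, which merges both C9 epimers into one enone without moving the C11=C12 bond.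

Step 17
Reactants: 29 (1R,2S,3E,7E,11E)-9-oxocembra-3,7,11,15(17)-tetraen-16,2-olide
Product: 30 (1R,2S,3E,7E,9R,11E)-9-hydroxycembra-3,7,11,15(17)-tetraen-16,2-olide
Conditions: (S)-2-methyl-CBS-oxazaborolidine (0.2 equiv), catecholborane (2 equiv), toluene, −78 °C
Reagents that add atoms: none
Why: Corey–Bakshi–Shibata reduction, in which the α-methylalkenyl side (C8) acts as the large and the C10 methylene as the small ketone substituent, so the (S)-catalyst should deliver hydride to give 9R (same sense as acetophenone to (R)-1-phenylethanol); catecholborane at −78 °C should spare the α-methylene lactone and the alkenes.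

Step 18
Reactants: 30 (1R,2S,3E,7E,9R,11E)-9-hydroxycembra-3,7,11,15(17)-tetraen-16,2-olide
Product: 31 (1R,2S,3E,7E,9R,11E)-9-acetoxycembra-3,7,11,15(17)-tetraen-16,2-olide
Conditions: Ac2O, pyridine, DMAP (cat.), CH2Cl2, 0 °C to rt
Reagents that add atoms: acetic anhydride CC(=O)OC(C)=O
Why: DMAP-catalysed acylation of the secondary allylic alcohol with retention at C9, giving the target.

**Compound list**

1 | pent-3-yn-1-ol | CC#CCCO | starting material
2 | 5-bromopent-2-yne | CC#CCCBr | intermediate
3 | ethyl but-2-ynoate | CC#CC(=O)OCC | starting material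
4 | pent-3-yn-1-ylmagnesium bromide | CC#CCC[Mg]Br | intermediate
5 | ethyl (2E)-3-methyloct-2-en-6-ynoate | CCOC(=O)/C=C(\C)CCC#CC | intermediate
6 | (2E)-3-methyloct-2-en-6-yn-1-ol | OC/C=C(\C)CCC#CC | intermediate
7 | (2E)-3-methyloct-2-en-6-ynal | O=C/C=C(\C)CCC#CC | intermediate
8 | hex-1-en-5-yne | C=CCCC#C | starting material
9 | dimethyl[(1E)-2-methylhexa-1,5-dien-1-yl]alane | C=CCC/C(C)=C/[Al](C)C | intermediate
10 | lithium butyl(dimethyl)[(1E)-2-methylhexa-1,5-dien-1-yl]aluminate | [Li+].C=CCC/C(C)=C/[Al-](C)(C)CCCC | intermediate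
11 | (3E)-4-methylocta-3,7-dien-1-ol | C=CCC/C(C)=C/CCO | intermediate
12 | tert-butyl{[(3E)-4-methylocta-3,7-dien-1-yl]oxy}diphenylsilane | C=CCC/C(C)=C/CCO[Si](c1ccccc1)(c1ccccc1)C(C)(C)C | intermediate
13 | 2-ethenyl-4,4,5,5-tetramethyl-1,3,2-dioxaborolane (vinylboronic acid pinacol ester) | C=CB1OC(C)(C)C(C)(C)O1 | starting material
14 | tert-butyl{[(3E,7E)-4-methyl-8-(4,4,5,5-tetramethyl-1,3,2-dioxaborolan-2-yl)octa-3,7-dien-1-yl]oxy}diphenylsilane | CC1(C)OB(/C=C/CC/C(C)=C/CCO[Si](c2ccccc2)(c2ccccc2)C(C)(C)C)OC1(C)C | intermediate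
15 | lithium chloromethyl ate complex of boronate 14 (boron bears pinacolate, CH2Cl and the E-alkenyl group) | [Li+].CC1(C)O[B-](CCl)(/C=C/CC/C(C)=C/CCO[Si](c2ccccc2)(c2ccccc2)C(C)(C)C)OC1(C)C | intermediate
16 | tert-butyl{[(3E,7E)-4-methyl-9-(4,4,5,5-tetramethyl-1,3,2-dioxaborolan-2-yl)nona-3,7-dien-1-yl]oxy}diphenylsilane | CC1(C)OB(C/C=C/CC/C(C)=C/CCO[Si](c2ccccc2)(c2ccccc2)C(C)(C)C)OC1(C)C | intermediate
17 | (6E,8R,9R,12E)-15-[(tert-butyldiphenylsilyl)oxy]-9-ethenyl-6,12-dimethylpentadeca-6,12-dien-2-yn-8-ol | O[C@@H](/C=C(\C)CCC#CC)[C@H](CC/C(C)=C/CCO[Si](c1ccccc1)(c1ccccc1)C(C)(C)C)C=C | intermediate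
18 | 17 carrying a 9-borabicyclo[3.3.1]nonan-9-yl group on the C8 oxygen and on the terminal carbon of the former vinyl group | C1CCC2CCCC1B2O[C@@H](/C=C(\C)CCC#CC)[C@H](CC/C(C)=C/CCO[Si](c1ccccc1)(c1ccccc1)C(C)(C)C)CCB1C2CCCC1CCC2 | intermediate
19 | (3R,4R,5E)-3-{(3E)-6-[(tert-butyldiphenylsilyl)oxy]-3-methylhex-3-en-1-yl}-6-methylundec-5-en-9-yne-1,4-diol | O[C@@H](/C=C(\C)CCC#CC)[C@H](CC/C(C)=C/CCO[Si](c1ccccc1)(c1ccccc1)C(C)(C)C)CCO | intermediate
20 | (3R,4R,5E)-3-[(3E)-6-hydroxy-3-methylhex-3-en-1-yl]-6-methylundec-5-en-9-yne-1,4-diol | O[C@@H](/C=C(\C)CCC#CC)[C@H](CC/C(C)=C/CCO)CCO | intermediate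
21 | γ-lactol (2-hydroxyoxolane, anomeric mixture) corresponding to lactone 22, C9 already an aldehyde | OC1O[C@@H](/C=C(\C)CCC#CC)[C@H](CC/C(C)=C/CC=O)C1 | intermediate
22 | (4R,5R)-5-[(1E)-2-methylhept-1-en-5-yn-1-yl]-4-[(3E)-3-methyl-6-oxohex-3-en-1-yl]oxolan-2-one | O=C1O[C@@H](/C=C(\C)CCC#CC)[C@H](CC/C(C)=C/CC=O)C1 | intermediate
23 | (1R,2R,3E,7E,11E)-9-[(triethylsilyl)oxy]cembra-3,7,11-trien-16,2-olide (C9 epimers) | C1C(=O)O[C@H]2/C=C(\C)CC/C=C(\C)C(O[Si](CC)(CC)CC)C/C=C(\C)CC[C@H]12 | intermediate
24 | lithium enolate of lactone 23 (C15=C16, O–Li) | C1=C(O[Li])O[C@H]2/C=C(\C)CC/C=C(\C)C(O[Si](CC)(CC)CC)C/C=C(\C)CC[C@H]12 | intermediate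
25 | 15-(dimethylaminomethyl) derivative of 23 (Mannich base, C15 configuration open) | CN(C)CC1C(=O)O[C@H]2/C=C(\C)CC/C=C(\C)C(O[Si](CC)(CC)CC)C/C=C(\C)CC[C@H]12 | intermediate
26 | 15-(trimethylammoniomethyl) derivative of 23, iodide salt | [I-].C[N+](C)(C)CC1C(=O)O[C@H]2/C=C(\C)CC/C=C(\C)C(O[Si](CC)(CC)CC)C/C=C(\C)CC[C@H]12 | intermediate
27 | (1R,2S,3E,7E,11E)-9-[(triethylsilyl)oxy]cembra-3,7,11,15(17)-tetraen-16,2-olide (C9 epimers) | C=C1C(=O)O[C@H]2/C=C(\C)CC/C=C(\C)C(O[Si](CC)(CC)CC)C/C=C(\C)CC[C@H]12 | intermediate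
28 | (1R,2S,3E,7E,11E)-9-hydroxycembra-3,7,11,15(17)-tetraen-16,2-olide (C9 epimers) | C=C1C(=O)O[C@H]2/C=C(\C)CC/C=C(\C)C(O)C/C=C(\C)CC[C@H]12 | intermediate
29 | (1R,2S,3E,7E,11E)-9-oxocembra-3,7,11,15(17)-tetraen-16,2-olide | C=C1C(=O)O[C@H]2/C=C(\C)CC/C=C(\C)C(=O)C/C=C(\C)CC[C@H]12 | intermediate
30 | (1R,2S,3E,7E,9R,11E)-9-hydroxycembra-3,7,11,15(17)-tetraen-16,2-olide | C=C1C(=O)O[C@H]2/C=C(\C)CC/C=C(\C)[C@H](O)C/C=C(\C)CC[C@H]12 | intermediate
31 | (1R,2S,3E,7E,9R,11E)-9-acetoxycembra-3,7,11,15(17)-tetraen-16,2-olide (CNP0129197.1) | C=C1C(=O)O[C@H]2/C=C(\C)CC/C=C(\C)[C@H](OC(C)=O)C/C=C(\C)CC[C@H]12 | target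

**Count and risks**

Total step count: 18. Longest linear sequence: 14 steps (steps 1–4 then 9–18; the branch through steps 5–8 is equally long).

Steps most likely to fail:

1. Step 13 (ring closure). What may go wrong: intermolecular coupling outrunning ring closure; loss of regiocontrol, with the aldehyde attacking C7 to give the smaller ring with an exocyclic ethylidene; or migration of the C11=C12 double bond into conjugation with the aldehyde before coupling. Fallback, closing the same bond by a Nozaki–Hiyama–Kishi reaction: it sets out from diol 19. Hydrozirconation with excess Cp2Zr(H)Cl (THF, rt to 40 °C, equilibration to the less hindered alkenylzirconium at C8) and iodinolysis with I2 should give the (E)-alkenyl iodide, (3R,4R,5E,9E)-3-{(3E)-6-[(tert-butyldiphenylsilyl)oxy]-3-methylhex-3-en-1-yl}-10-iodo-6-methylundeca-5,9-diene-1,4-diol F1. TBAF in THF should give the iodo triol F2, and TEMPO/PhI(OAc)2 as in step 12 the iodo aldehyde lactone F3. CrCl2 with catalytic NiCl2 in DMSO–THF at high dilution should then close C8–C9 to the macrocyclic allylic alcohol, (1R,2R,3E,7E,11E)-9-hydroxycembra-3,7,11-trien-16,2-olide F4 (C9 epimers). Et3SiCl and imidazole in CH2Cl2 bring the sequence back to 23.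

2. Step 17 (C9 reduction). What may go wrong: poor facial selectivity if the conformational bias of the macrocycle opposes the catalyst, or competing conjugate reduction of the α-methylene lactone. Fallback without the oxidation–reduction detour: it sets out from 28. The two C9 epimers are separated by chromatography; the 9R epimer is 30 itself, and the 9S epimer, (1R,2S,3E,7E,9S,11E)-9-hydroxycembra-3,7,11,15(17)-tetraen-16,2-olide F5, is inverted and acetylated in one operation by Mitsunobu esterification with acetic acid (PPh3, DIAD, AcOH, toluene, 0 °C). The sequence comes back at 31, with the 9R portion re-entering at 30.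

3. Step 12 (double oxidation). What may go wrong: oxidation of the secondary allylic C2 hydroxyl before the lactol forms, over-oxidation, or acid-promoted migration of the C11=C12 double bond into conjugation with the new aldehyde during the long reaction. Fallback that separates lactone formation from aldehyde formation: it sets out from 19, where the C9 oxygen is still silylated. TEMPO/PhI(OAc)2 (2.2 equiv, CH2Cl2) should convert only the 1,4-diol into the lactone silyl ether, (4R,5R)-4-{(3E)-6-[(tert-butyldiphenylsilyl)oxy]-3-methylhex-3-en-1-yl}-5-[(1E)-2-methylhept-1-en-5-yn-1-yl]oxolan-2-one F6. TBAF buffered with AcOH should give the hydroxy lactone F7, and a brief Parikh–Doering oxidation (SO3·pyridine, DMSO, iPr2NEt, 0 °C) leads back to 22.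

**Further compounds**

F1 | step 13 | (3R,4R,5E,9E)-3-{(3E)-6-[(tert-butyldiphenylsilyl)oxy]-3-methylhex-3-en-1-yl}-10-iodo-6-methylundeca-5,9-diene-1,4-diol | O[C@@H](/C=C(\C)CC/C=C(\C)I)[C@H](CC/C(C)=C/CCO[Si](c1ccccc1)(c1ccccc1)C(C)(C)C)CCO
F2 | step 13 | (3R,4R,5E,9E)-3-[(3E)-6-hydroxy-3-methylhex-3-en-1-yl]-10-iodo-6-methylundeca-5,9-diene-1,4-diol | O[C@@H](/C=C(\C)CC/C=C(\C)I)[C@H](CC/C(C)=C/CCO)CCO
F3 | step 13 | (4R,5R)-5-[(1E,5E)-6-iodo-2-methylhepta-1,5-dien-1-yl]-4-[(3E)-3-methyl-6-oxohex-3-en-1-yl]oxolan-2-one | O=C1O[C@@H](/C=C(\C)CC/C=C(\C)I)[C@H](CC/C(C)=C/CC=O)C1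
F4 | step 13 | (1R,2R,3E,7E,11E)-9-hydroxycembra-3,7,11-trien-16,2-olide (C9 epimers) | C1C(=O)O[C@H]2/C=C(\C)CC/C=C(\C)C(O)C/C=C(\C)CC[C@H]12
F5 | step 17 | (1R,2S,3E,7E,9S,11E)-9-hydroxycembra-3,7,11,15(17)-tetraen-16,2-olide | C=C1C(=O)O[C@H]2/C=C(\C)CC/C=C(\C)[C@@H](O)C/C=C(\C)CC[C@H]12
F6 | step 12 | (4R,5R)-4-{(3E)-6-[(tert-butyldiphenylsilyl)oxy]-3-methylhex-3-en-1-yl}-5-[(1E)-2-methylhept-1-en-5-yn-1-yl]oxolan-2-one | O=C1O[C@@H](/C=C(\C)CCC#CC)[C@H](CC/C(C)=C/CCO[Si](c2ccccc2)(c2ccccc2)C(C)(C)C)C1
F7 | step 12 | (4R,5R)-4-[(3E)-6-hydroxy-3-methylhex-3-en-1-yl]-5-[(1E)-2-methylhept-1-en-5-yn-1-yl]oxolan-2-one | O=C1O[C@@H](/C=C(\C)CCC#CC)[C@H](CC/C(C)=C/CCO)C1
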